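4 questions stand on this flask, and I answer them with one number.

| flask | Ve | Qe | Qa | remark | time |
|---|---|---|---|---|---|
| summer | 0.30 M | 10 mM | 79 mM | run made earlier |  |
| spring | 0.30 M | 22 mM | 79 mM | run made earlier |  |
| autumn | 0.30 M | 15 mM | 120 mM | run made earlier |  |
| flask | 0.30 M | 15 mM | 79 mM |  | 1.5 h |

- summer (time / min: Uv / %, Jo / %): 10.0: 49.5, 26.9; 20.0: 54.4, 29.0; 25.0: 53.8, 29.3; 40.0: 53.8, 28.6; 50.0: 52.9, 28.9
- spring (time / min: Uv / %, Jo / %): 10.0: 53.4, 29.3; 20.0: 53.2, 29.4; 25.0: 54.1, 29.1; 40.0: 52.4, 29.7; 50.0: 51.2, 29.4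
- autumn (time / min: Uv / %, Jo / %): 10.0: 52.0, 27.8; 20.0: 54.4, 28.8; 30.0: 53.2, 29.5; 40.0: 53.2, 28.8; 50.0: 52.9, 29.5

(scatter of a reading: 0.5 percentage points)



- share of Uv in Uv plus Jo at 2.0 s
- share of Uv in Uv plus Jo at 1.5 min
- share of Uv in Uv plus Jo at 1.5 h
- which of Uv and Jo there is more of at 1.5 h

Ve is the limiting reagent, so I keep a ledger in fractions of its charge. In the spring run at 10.0 min the books read 53.4% to Uv, 29.3% to Jo and 17.3% to no reading. At 50.0 min the same run reads 51.2%, 29.4% and 19.4%. So Jo stands still within the scatter of 0.5 percentage points, while the entry passes from Uv to the unread column.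

An even split of Uv and Jo, a share of 0.5, is my zero, and the distance of the share of Uv from that zero is the tilt, here as read in the spring run at 10.0 min: 15 points. At 50.0 min that run reads 14 points, so it loses 1 point in 40.0 min, a rough reading of a small difference.

My flask has the same Qa and 0.682 of the spring Qe. I assume the loss runs in proportion to Qe, which gives 1.4 points by 1.5 h. The tilt there is 13 points, a share of 63.1%, with Uv ahead. For 2.0 s, which no run samples, and for 1.5 min I keep the share read in the spring run at 10.0 min, 64.6%.

The forecast says 65%, 64.9% and 63.7%, with Uv ahead: "Later, Uv drifts down while Jo stays flat". My last share lies below its figure.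

The flask gives 65.5%, 65.5% and 63.0%, with Uv ahead at 50.5% against 29.7% of Jo.

    Qe + Qa ⇌ Wy (K = 7.50 /M, k = 3.90 /M/min)
    Ve + Qe ⇌ Uv + Qe, rate k2*[Ve]*[Qe] forward; the back reaction follows from the equilibrium constant (K = 20.0, k = 19.0 /M/min)
    Ve + Qe ⇌ Jo + Qe, rate k3*[Ve]*[Qe] forward; the back reaction follows from the equilibrium constant (K = 13.0, k = 10.0 /M/min)
    Ve + Qe ⇌ Gy + Qe, rate k4*[Ve]*[Qe] forward; the back reaction follows from the equilibrium constant (K = 14.0, k = 4.40 /M/min)

In tilt, the flask stands at 16 points at 1.5 min and 13 points at 1.5 h, beside my 15 points less 1.4 points. The neighbouring flask changes one thing: Ve is charged at 0.12 M instead of 0.30 M. Qe and Qa are charged as in the flask, and in fractions of the charge my reckoning holds no term for Ve, so it gives the same 13 points there. The neighbour ends with 50.5% Uv, 29.7% Jo and 2.29% Ve left, a share of 63.0%, which is a tilt of 13 points.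

The runs stem from a simulated flask with constants of no real substance, and the scatter is random.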